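**Plan**
- The target is quercetin 4'-O-sulfate. In retrosynthesis the sulfate is masked as its neopentyl diester, O3 and O3' as benzyl ethers and O7 as a silyl ether.
- Ring A is cut at C8–C8a, C7–C8, C5–C6 and C4a–C5, giving a 4-pyranon-6-yl diazomethyl ketone and (triisopropylsilyloxy)acetylene.
- The enabling feature: ring C is the 3-hydroxy-4-pyranone nucleus of kojic acid, with a free C–H (future C4a) next to the carbon bearing the one-carbon side chain (future C8a). Ring A carries its oxygens at C5 and C7, the meta pattern that a ketene carbon and a siloxyalkyne carbon supply.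
- The C2–C1' bond is cut by Suzuki coupling of O-benzyl-6-bromokojic acid with a ring B boronate that already carries the masked sulfate.
- Forward order: ring C is bought, ring B is attached, CH2OH is taken to COCHN2, ring A is closed in one operation, and three deprotections follow.
- There are no stereocentres; the only selectivity is regiochemical and comes from the polarisation of the siloxyalkyne.

Key step: step 12

Remark: the target is drawn as the free aryl hydrogen sulfate, so the sodium salt formed in the last step is protonated by brief cold acidification; the salt would be the form for storage.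

**Route**

Step 1
Reactants: 1 2-(benzyloxy)phenol
Product: 2 4-bromo-2-(benzyloxy)phenol
Conditions: NBS (1.0 equiv), MeCN, 0 °C
Reagents that add atoms: N-bromosuccinimide, O=C1CCC(=O)N1Br
Why: Electrophilic aromatic bromination in which the free hydroxyl is the stronger director, so bromine should enter para to it as in the bromination of guaiacol.

Step 2
Reactants: 2 4-bromo-2-(benzyloxy)phenol
Product: 3 2-(benzyloxy)-4-(4,4,5,5-tetramethyl-1,3,2-dioxaborolan-2-yl)phenol
Conditions: B2pin2, Pd(dppf)Cl2 (3 mol %), KOAc, 1,4-dioxane, 85 °C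
Reagents that add atoms: bis(pinacolato)diboron, CC1(C)OB(OC1(C)C)B1OC(C)(C)C(C)(C)O1
Why: Miyaura borylation of an aryl bromide by zerovalent palladium, a reaction that tolerates free phenols under acetate base.

Step 3
Reactants: 4 neopentyl alcohol
Product: 5 neopentyl chlorosulfate
Conditions: SO2Cl2, pyridine, Et2O, −78 °C to rt
Reagents that add atoms: sulfuryl chloride, ClS(Cl)(=O)=O
Why: Chlorosulfation of a primary alcohol with sulfuryl chloride at low temperature, the neopentyl carbon being too hindered for chloride to displace the chlorosulfate.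

Step 4
Reactants: 3 2-(benzyloxy)-4-(4,4,5,5-tetramethyl-1,3,2-dioxaborolan-2-yl)phenol; 5 neopentyl chlorosulfate
Product: 7 2-(benzyloxy)-4-(4,4,5,5-tetramethyl-1,3,2-dioxaborolan-2-yl)phenyl neopentyl sulfate, via sodium phenoxide 6 (not isolated)
Conditions: NaN(SiMe3)2, THF, −78 °C; then 5, −78 to 0 °C
Reagents that add atoms: none
Why: O-sulfonylation of a phenoxide by an alkyl chlorosulfate gives the neutral mixed sulfate diester, which masks the sulfate for the following steps.

Step 5
Reactants: 8 kojic acid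
Product: 9 2-bromo-3-hydroxy-6-(hydroxymethyl)-4H-pyran-4-one (6-bromokojic acid)
Conditions: NBS (1.05 equiv), DMF, 0 °C to rt
Reagents that add atoms: N-bromosuccinimide, O=C1CCC(=O)N1Br
Why: Electrophilic bromination of the enolic 3-hydroxy-4-pyranone at the ring position ortho to the hydroxyl, the established site of electrophilic substitution of kojic acid.

Step 6
Reactants: 9 2-bromo-3-hydroxy-6-(hydroxymethyl)-4H-pyran-4-one
Product: 10 3-(benzyloxy)-2-bromo-6-(hydroxymethyl)-4H-pyran-4-one
Conditions: BnBr, K2CO3, DMF, rt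
Reagents that add atoms: benzyl bromide, BrCc1ccccc1
Why: Williamson etherification in which carbonate deprotonates only the acidic enolic hydroxyl, so the primary alcohol should stay free.

Step 7
Reactants: 10 3-(benzyloxy)-2-bromo-6-(hydroxymethyl)-4H-pyran-4-one; 7 2-(benzyloxy)-4-(4,4,5,5-tetramethyl-1,3,2-dioxaborolan-2-yl)phenyl neopentyl sulfate
Product: 11 2-(benzyloxy)-4-[3-(benzyloxy)-6-(hydroxymethyl)-4-oxo-4H-pyran-2-yl]phenyl neopentyl sulfate
Conditions: Pd(dppf)Cl2 (5 mol %), CsF, anhydrous 1,4-dioxane, 80 °C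
Reagents that add atoms: none
Why: Suzuki–Miyaura coupling of a 2-bromo-4-pyranone (a vinylogous acyl bromide that adds readily to zerovalent palladium) under anhydrous fluoride activation, chosen so that the sulfate diester never meets aqueous base.

Step 8
Reactants: 11 2-(benzyloxy)-4-[3-(benzyloxy)-6-(hydroxymethyl)-4-oxo-4H-pyran-2-yl]phenyl neopentyl sulfate
Product: 13 5-(benzyloxy)-6-{3-(benzyloxy)-4-[(neopentyloxy)sulfonyloxy]phenyl}-4-oxo-4H-pyran-2-carboxylic acid, via aldehyde 12 (not isolated)
Conditions: CrO3, H2SO4, H2O, acetone, 0 °C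
Reagents that add atoms: water, O
Why: Jones oxidation of the primary alcohol through the aldehyde hydrate, the standard conversion of O-benzylkojic acid into O-benzylcomenic acid, under cold acid that benzyl ethers and the sulfate diester tolerate.

Step 9
Reactants: 13 5-(benzyloxy)-6-{3-(benzyloxy)-4-[(neopentyloxy)sulfonyloxy]phenyl}-4-oxo-4H-pyran-2-carboxylic acid
Product: 15 2-(benzyloxy)-4-[3-(benzyloxy)-6-(2-diazoacetyl)-4-oxo-4H-pyran-2-yl]phenyl neopentyl sulfate, via acid chloride 14 (not isolated)
Conditions: (COCl)2, DMF (cat.), CH2Cl2, 0 °C to rt; evaporate; CH2N2 (3 equiv), Et2O–THF, 0 °C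
Reagents that add atoms: diazomethane, C=[N+]=[N-]
Why: Acid chloride formation followed by acylation of diazomethane (first stage of the Arndt–Eistert sequence), with excess diazomethane removing HCl as chloromethane, as is known for chromone-2-carbonyl chlorides.

Step 10
Reactants: 16 trimethylsilylacetylene; 17 triisopropylsilyl trifluoromethanesulfonate
Product: 20 triisopropyl{[(trimethylsilyl)ethynyl]oxy}silane, via lithium silylacetylide 18 (not isolated), via lithium silylethynolate 19 (not isolated)
Conditions: n-BuLi, THF, −78 °C; t-BuOOH/LiN(SiMe3)2, THF, −78 to 0 °C; then 17, −78 to 0 °C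
Reagents that add atoms: tert-butyl hydroperoxide, CC(C)(C)OO
Why: Electrophilic oxygenation of a lithium acetylide by lithium tert-butyl peroxide gives the ynolate, which the hard and bulky silyl triflate should trap on oxygen and not on carbon.

Step 11
Reactants: 20 triisopropyl{[(trimethylsilyl)ethynyl]oxy}silane
Product: 21 (triisopropylsilyloxy)acetylene
Conditions: K2CO3 (cat.), MeOH, 0 °C; pentane extraction
Reagents that add atoms: none
Why: Base-catalysed protodesilylation of an alkynyl C–SiMe3 bond, which should be much faster than methoxide attack at the hindered triisopropylsilyl ether.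

Step 12
Reactants: 15 2-(benzyloxy)-4-[3-(benzyloxy)-6-(2-diazoacetyl)-4-oxo-4H-pyran-2-yl]phenyl neopentyl sulfate; 21 (triisopropylsilyloxy)acetylene
Product: 26 2-(benzyloxy)-4-[3-(benzyloxy)-5-hydroxy-4-oxo-7-(triisopropylsilyloxy)-4H-chromen-2-yl]phenyl neopentyl sulfate, via pyranonylketene 22 (not isolated), via cyclobutenone 23 (not isolated), via dienylketene 24 (not isolated), via cyclohexadienone 25 (not isolated)
Conditions: 21 (3 equiv), ClCH2CH2Cl, hν (420 nm LEDs), 20 °C; then 80 °C in the dark
Reagents that add atoms: none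
Why: Proposed new method: photolysis of the diazoketone should trigger a Wolff rearrangement in which the pyranonyl group shifts to the diazo carbon (C8–C8a), the pyranonylketene adds the siloxyalkyne by [2+2] cycloaddition (C5–C6 and C7–C8), the 4-pyranonylcyclobutenone opens by reversible four-electron electrocyclic cleavage to a dienylketene, and this closes onto the pyranone C5–H carbon (C4a–C5), after which enolisation of the doubly activated C4a–H aromatises ring A. The closest known reaction type is the Danheiser benzannulation of aryl and heteroaryl diazomethyl ketones with siloxyalkynes; the untested element is a 4-pyranone C=C bond as the terminating unit, which should be at least as willing as a benzene or furan bond because the pyranone is only weakly aromatic and its C5 is the nucleophilic α-carbon of a vinylogous ester facing the electrophilic ketene carbon. Ring A is closed by a thermal disrotatory six-electron electrocyclisation that forms a six-membered carbocycle. No stereocentre is created. The step needs the 5-OH and the 7-siloxy group meta to each other: the unsubstituted, nucleophilic alkyne carbon attacks the ketene carbonyl carbon, so that carbon becomes C5 and the siloxy carbon C7, and closure can engage only the single C–H carbon next to the side chain. Irradiation at 420 nm, where the diazoketone but not the 2-aryl-4-pyranone absorbs, is chosen to avoid pyranone photorearrangement, and the chelated 5-OH should not be acylated by ketene intermediates.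

Step 13
Reactants: 26 2-(benzyloxy)-4-[3-(benzyloxy)-5-hydroxy-4-oxo-7-(triisopropylsilyloxy)-4H-chromen-2-yl]phenyl neopentyl sulfate
Product: 27 2-(benzyloxy)-4-[3-(benzyloxy)-5,7-dihydroxy-4-oxo-4H-chromen-2-yl]phenyl neopentyl sulfate
Conditions: Bu4NF, AcOH, THF, 0 °C
Reagents that add atoms: none
Why: Fluoride cleavage of an aryl silyl ether, buffered with acetic acid so that the sulfate diester and the chromone are not exposed to basic phenoxide or fluoride.

Step 14
Reactants: 27 2-(benzyloxy)-4-[3-(benzyloxy)-5,7-dihydroxy-4-oxo-4H-chromen-2-yl]phenyl neopentyl sulfate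
Product: 28 2-hydroxy-4-(3,5,7-trihydroxy-4-oxo-4H-chromen-2-yl)phenyl neopentyl sulfate
Conditions: H2 (1 atm), Pd/C, EtOAc–MeOH, rt
Reagents that add atoms: none
Why: Catalytic hydrogenolysis of the two benzyl ethers, conditions under which the tetrasubstituted flavonol C2=C3 bond and the neopentyl sulfate diester should not be reduced.

Step 15
Reactants: 28 2-hydroxy-4-(3,5,7-trihydroxy-4-oxo-4H-chromen-2-yl)phenyl neopentyl sulfate
Product: 30 2-hydroxy-4-(3,5,7-trihydroxy-4-oxo-4H-chromen-2-yl)phenyl hydrogen sulfate (quercetin 4'-O-sulfate), via sodium sulfate salt 29 (not isolated)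
Conditions: NaN3, DMF, 70 °C, Ar; then cold 0.1 M HCl, C18 desalting, lyophilisation
Reagents that add atoms: none
Why: SN2 dealkylation at the neopentyl carbon by azide with the aryl sulfate monoanion as leaving group, the standard unmasking of neopentyl sulfate diesters, followed by protonation of the salt.

**Compound list**
1 | 2-(benzyloxy)phenol | Oc1ccccc1OCc1ccccc1 | starting material
2 | 4-bromo-2-(benzyloxy)phenol | Oc1ccc(Br)cc1OCc1ccccc1 | intermediate
3 | 2-(benzyloxy)-4-(4,4,5,5-tetramethyl-1,3,2-dioxaborolan-2-yl)phenol | Oc1ccc(B2OC(C)(C)C(C)(C)O2)cc1OCc1ccccc1 | intermediate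
4 | neopentyl alcohol | CC(C)(C)CO | starting material
5 | neopentyl chlorosulfate | CC(C)(C)COS(=O)(=O)Cl | intermediate
6 | sodium 2-(benzyloxy)-4-(4,4,5,5-tetramethyl-1,3,2-dioxaborolan-2-yl)phenoxide | [Na+].[O-]c1ccc(B2OC(C)(C)C(C)(C)O2)cc1OCc1ccccc1 | intermediate
7 | 2-(benzyloxy)-4-(4,4,5,5-tetramethyl-1,3,2-dioxaborolan-2-yl)phenyl neopentyl sulfate | CC(C)(C)COS(=O)(=O)Oc1ccc(B2OC(C)(C)C(C)(C)O2)cc1OCc1ccccc1 | intermediate
8 | kojic acid | O=c1cc(CO)occ1O | starting material
9 | 2-bromo-3-hydroxy-6-(hydroxymethyl)-4H-pyran-4-one | O=c1cc(CO)oc(Br)c1O | intermediate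
10 | 3-(benzyloxy)-2-bromo-6-(hydroxymethyl)-4H-pyran-4-one | O=c1cc(CO)oc(Br)c1OCc1ccccc1 | intermediate
11 | 2-(benzyloxy)-4-[3-(benzyloxy)-6-(hydroxymethyl)-4-oxo-4H-pyran-2-yl]phenyl neopentyl sulfate | O=c1cc(CO)oc(-c2ccc(OS(=O)(=O)OCC(C)(C)C)c(OCc3ccccc3)c2)c1OCc1ccccc1 | intermediate
12 | 2-(benzyloxy)-4-[3-(benzyloxy)-6-formyl-4-oxo-4H-pyran-2-yl]phenyl neopentyl sulfate | O=Cc1cc(=O)c(OCc2ccccc2)c(-c2ccc(OS(=O)(=O)OCC(C)(C)C)c(OCc3ccccc3)c2)o1 | intermediate
13 | 5-(benzyloxy)-6-{3-(benzyloxy)-4-[(neopentyloxy)sulfonyloxy]phenyl}-4-oxo-4H-pyran-2-carboxylic acid | OC(=O)c1cc(=O)c(OCc2ccccc2)c(-c2ccc(OS(=O)(=O)OCC(C)(C)C)c(OCc3ccccc3)c2)o1 | intermediate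
14 | 5-(benzyloxy)-6-{3-(benzyloxy)-4-[(neopentyloxy)sulfonyloxy]phenyl}-4-oxo-4H-pyran-2-carbonyl chloride | ClC(=O)c1cc(=O)c(OCc2ccccc2)c(-c2ccc(OS(=O)(=O)OCC(C)(C)C)c(OCc3ccccc3)c2)o1 | intermediate
15 | 2-(benzyloxy)-4-[3-(benzyloxy)-6-(2-diazoacetyl)-4-oxo-4H-pyran-2-yl]phenyl neopentyl sulfate | [N-]=[N+]=CC(=O)c1cc(=O)c(OCc2ccccc2)c(-c2ccc(OS(=O)(=O)OCC(C)(C)C)c(OCc3ccccc3)c2)o1 | intermediate
16 | trimethylsilylacetylene | C#C[Si](C)(C)C | starting material
17 | triisopropylsilyl trifluoromethanesulfonate | CC(C)[Si](OS(=O)(=O)C(F)(F)F)(C(C)C)C(C)C | starting material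
18 | lithium (trimethylsilyl)acetylide | [Li+].[C-]#C[Si](C)(C)C | intermediate
19 | lithium 2-(trimethylsilyl)ethynolate | [Li+].[O-]C#C[Si](C)(C)C | intermediate
20 | triisopropyl{[(trimethylsilyl)ethynyl]oxy}silane | C[Si](C)(C)C#CO[Si](C(C)C)(C(C)C)C(C)C | intermediate
21 | (triisopropylsilyloxy)acetylene | C#CO[Si](C(C)C)(C(C)C)C(C)C | intermediate
22 | 2-(benzyloxy)-4-[3-(benzyloxy)-4-oxo-6-(2-oxoethenyl)-4H-pyran-2-yl]phenyl neopentyl sulfate (pyranonylketene) | O=C=Cc1cc(=O)c(OCc2ccccc2)c(-c2ccc(OS(=O)(=O)OCC(C)(C)C)c(OCc3ccccc3)c2)o1 | intermediate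
23 | 2-(benzyloxy)-4-{3-(benzyloxy)-4-oxo-6-[4-oxo-2-(triisopropylsilyloxy)cyclobut-2-en-1-yl]-4H-pyran-2-yl}phenyl neopentyl sulfate (racemic) | O=C1C=C(O[Si](C(C)C)(C(C)C)C(C)C)C1c1cc(=O)c(OCc2ccccc2)c(-c2ccc(OS(=O)(=O)OCC(C)(C)C)c(OCc3ccccc3)c2)o1 | intermediate
24 | 2-(benzyloxy)-4-{3-(benzyloxy)-4-oxo-6-[(1E)-4-oxo-2-(triisopropylsilyloxy)buta-1,3-dien-1-yl]-4H-pyran-2-yl}phenyl neopentyl sulfate (ketene arm cis to the pyranonyl group) | O=C=C/C(O[Si](C(C)C)(C(C)C)C(C)C)=C\c1cc(=O)c(OCc2ccccc2)c(-c2ccc(OS(=O)(=O)OCC(C)(C)C)c(OCc3ccccc3)c2)o1 | intermediate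
25 | 2-(benzyloxy)-4-[3-(benzyloxy)-4,5-dioxo-7-(triisopropylsilyloxy)-4a,5-dihydro-4H-chromen-2-yl]phenyl neopentyl sulfate (racemic keto tautomer) | O=C1C=C(O[Si](C(C)C)(C(C)C)C(C)C)C=C2OC(-c3ccc(OS(=O)(=O)OCC(C)(C)C)c(OCc4ccccc4)c3)=C(OCc3ccccc3)C(=O)C12 | intermediate
26 | 2-(benzyloxy)-4-[3-(benzyloxy)-5-hydroxy-4-oxo-7-(triisopropylsilyloxy)-4H-chromen-2-yl]phenyl neopentyl sulfate | O=c1c(OCc2ccccc2)c(-c2ccc(OS(=O)(=O)OCC(C)(C)C)c(OCc3ccccc3)c2)oc2cc(O[Si](C(C)C)(C(C)C)C(C)C)cc(O)c12 | intermediate
27 | 2-(benzyloxy)-4-[3-(benzyloxy)-5,7-dihydroxy-4-oxo-4H-chromen-2-yl]phenyl neopentyl sulfate | O=c1c(OCc2ccccc2)c(-c2ccc(OS(=O)(=O)OCC(C)(C)C)c(OCc3ccccc3)c2)oc2cc(O)cc(O)c12 | intermediate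
28 | 2-hydroxy-4-(3,5,7-trihydroxy-4-oxo-4H-chromen-2-yl)phenyl neopentyl sulfate | O=c1c(O)c(-c2ccc(OS(=O)(=O)OCC(C)(C)C)c(O)c2)oc2cc(O)cc(O)c12 | intermediate
29 | sodium 2-hydroxy-4-(3,5,7-trihydroxy-4-oxo-4H-chromen-2-yl)phenyl sulfate | [Na+].O=c1c(O)c(-c2ccc(OS(=O)(=O)[O-])c(O)c2)oc2cc(O)cc(O)c12 | intermediate
30 | 2-hydroxy-4-(3,5,7-trihydroxy-4-oxo-4H-chromen-2-yl)phenyl hydrogen sulfate (quercetin 4'-O-sulfate) | O=c1c(O)c(-c2ccc(OS(=O)(=O)O)c(O)c2)oc2cc(O)cc(O)c12 | target

**Count**
Total steps: 15. Longest linear sequence: 10 steps (steps 1, 2, 4, 7, 8, 9, 12, 13, 14, 15).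

**Three steps most likely to fail**

The ring A annulation of step 12 is the most exposed operation. The arylpyranone may undergo its own photorearrangement, the ketene may dimerise before it meets the alkyne, or the dienylketene may fail to close onto the pyranone carbon and be diverted. The fallback for step 12 gives up the ring A annulation and reaches 28 from an intact flavonol by known protecting-group chemistry; it sets out from 5 and comes back to the route at 28. Commercial quercetin F1 would be heated with dichlorodiphenylmethane in diphenyl ether at 175 °C to give quercetin 3',4'-O-diphenylmethylene ketal F2 as the catechol-protected flavonol. Benzylation of O3 and O7 with BnBr and K2CO3 in DMF would give 3,7-di-O-benzylquercetin 3',4'-O-diphenylmethylene ketal F3 with the chelated 5-OH left free, and AcOH–H2O at reflux would remove the ketal to give 3,7-di-O-benzylquercetin F4 as the free catechol. One equivalent of NaN(SiMe3)2 followed by 5 should sulfate the more acidic 4'-OH, as in the known 4'-selective alkylation of this catechol, to give 3,7-di-O-benzylquercetin 4'-(neopentyl sulfate) F5 as the mixed diester. Hydrogenolysis over Pd/C would then give 28, and step 15 follows.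

The cross-coupling of step 7 comes second. The neopentyl group may be lost or the aryl–O–S bond cleaved under the basic coupling, and the boronate may protodeboronate. The fallback for step 7 installs the sulfate after the coupling; it sets out from 3 and comes back to the route at 11. Boronate 3 would be coupled with 10 under ordinary aqueous conditions (Pd(dppf)Cl2, K3PO4, dioxane–H2O, 80 °C) to give 3-(benzyloxy)-2-[3-(benzyloxy)-4-hydroxyphenyl]-6-(hydroxymethyl)-4H-pyran-4-one F6 as the free phenol. Deprotonation of the phenol alone with one equivalent of NaN(SiMe3)2 at −78 °C and addition of 5 would give 11.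

The protodesilylation of step 11 comes third. Methoxide may attack the O–Si bond, methanol may add to the ynol ether, and the volatile product may be lost on concentration. The fallback for step 11 oxygenates the parent acetylide directly, so no C-silyl group has to be removed; it sets out from 17 and comes back to the route at 21. Commercial ethynylmagnesium bromide F7 in THF would be oxygenated with lithium tert-butyl peroxide to bromomagnesium ethynolate F8 in solution, which would be silylated on oxygen with 17 at −78 °C to give 21.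

**Further compounds**
F1 | step 12 | quercetin | O=c1c(O)c(-c2ccc(O)c(O)c2)oc2cc(O)cc(O)c12
F2 | step 12 | quercetin 3',4'-O-diphenylmethylene ketal | O=c1c(O)c(-c2ccc3OC(c4ccccc4)(c4ccccc4)Oc3c2)oc2cc(O)cc(O)c12
F3 | step 12 | 3,7-di-O-benzylquercetin 3',4'-O-diphenylmethylene ketal | O=c1c(OCc2ccccc2)c(-c2ccc3OC(c4ccccc4)(c4ccccc4)Oc3c2)oc2cc(OCc3ccccc3)cc(O)c12
F4 | step 12 | 3,7-di-O-benzylquercetin | O=c1c(OCc2ccccc2)c(-c2ccc(O)c(O)c2)oc2cc(OCc3ccccc3)cc(O)c12
F5 | step 12 | 3,7-di-O-benzylquercetin 4'-(neopentyl sulfate) | O=c1c(OCc2ccccc2)c(-c2ccc(OS(=O)(=O)OCC(C)(C)C)c(O)c2)oc2cc(OCc3ccccc3)cc(O)c12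
F6 | step 7 | 3-(benzyloxy)-2-[3-(benzyloxy)-4-hydroxyphenyl]-6-(hydroxymethyl)-4H-pyran-4-one | O=c1cc(CO)oc(-c2ccc(O)c(OCc3ccccc3)c2)c1OCc1ccccc1
F7 | step 11 | ethynylmagnesium bromide | C#C[Mg]Br
F8 | step 11 | bromomagnesium ethynolate | [Mg+2].[Br-].[O-]C#C
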